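All runs stem from a simulated flask on assumed constants, and the scatter is random.

In a one-step world every free monomer that reacts enters a chain and each initiator begins one chain, so the average folds into one number: 21.3, the units of charge per initiator, a statistical chain length. Multiplied by the fraction of the charge that ends in chains, it gives the average, provided the initiator has begun its chains. It speaks of dp, not of c.

| setting | amber | flask |
|---|---|---|
| free monomer | 0.50 M (fed, over 50 h) | 0.50 M (fed, over 50 h) |
| transfer agent | 0.15 M | 0.150 M |
| initiator | 4.7 mol% | 4.7 mol% |
| remark | the very flask that is asked about, followed so far |  |
| time |  | 6.0 d |

- amber (time / h: monomer in chains / %, free monomer / %): 1.00: 0, 1.1; 2.00: 0.1, 3.5; 3.00: 1.2, 5.6; 6.00: 1.1, 8.9; 12.0: 3.0, 18.4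

(each reading ± 1 percentage point)

- the average divides the monomer in chains by the number of chains begun, living and dead together
- the earlier runs do not show the number of chains; that part of a forecast is a guess
- percentages count the whole charge, also what has not yet gone in

* average number of monomer units in a chain (chains begun, living or dead) at 6.0 d
* part of the free monomer that has reacted at 6.0 d

Is that one number enough for this flask? By 12.0 h the steady feed has put in 24.0% of the charge and free monomer reads 18.4%, so 5.60% has reacted, yet monomer in chains reads 3.0%. That gives a selectivity for chains of 0.536, less than one, and loose, with 1 percentage point of scatter on each reading. So on these readings one number looks not to be enough. If that fraction holds and the charge reacts out, I commit to 11.4 units. The forecast gives dp 3, lower than mine, and c 83%; on dp it says, "Chain count is a guess".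

The flask gives dp 5.51 and c 99.1%.

    free monomer + initiator → living end + monomer in chains (k = 0.440 M⁻¹ h⁻¹)
    free monomer + living end → monomer in chains + living end, rate k2*[living end]*[free monomer] (k = 2.70 M⁻¹ h⁻¹)
    living end + transfer agent → dead chain (kL = 0.540 M⁻¹ h⁻¹)
    free monomer → uncatalysed product (k = 0.0370 h⁻¹)

At 6.00 d this flask holds 73.6% of the charge as uncatalysed product and 25.6% as monomer in chains, and its average stands below my 11.4 units. 21.3 times the part in chains is 5.45, level with the average.

On the neighbour charged with 2.0 M of free monomer the loading is held, so 21.3 stands, and its 63.3% in chains gives 13.5. The computed dp there is 13.5.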